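The readings stem from a simulated flask with constants of no real substance; noise was put on by code.

The easy step first: a second end group has two fates, coupling with a first end group at rate k·A·B or decomposing at rate kd·B, where A and B are the concentrations of first and second end groups and k and kd the rate constants. So you can ask at which A the two fates are equal.

| setting | winter | flask |
|---|---|---|
| first end groups | 1 M | 1.0 M |
| second end groups | 1 M | 1.00 M |
| remark | the very flask that is asked about, followed so far |  |
| time |  | 2.5 d |

winter run (percent of the first end groups charged)

| time / h | links / % | first end groups / % |
|---|---|---|
| 1.00 | 27 | 74 |
| 1.50 | 32 | 66 |
| 2.50 | 42 | 56 |
| 4.00 | 46 | 52 |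
| 8.00 | 55 | 43 |
| 12.0 | 52 | 46 |

(each reading ± 1.5 percentage points)

* average number of monomer units in a chain (unreacted monomers counted as chains of one) at 2.5 d
* part of the first end groups that has reacted at 2.5 d

- each molecule carries two end groups: a chain counts once for every two ends that are left, dead ends included; the units are half of the end groups of the two monomers charged
- steps thought possible: first end groups + second end groups <-> links + released group; second end groups -> decomposed reagent; links -> over-reaction product
- a link that another step uses up counts as cut, two dead ends; so do two ends of one kind that react with each other

You asked for a quick number and your hunch was that the winter plateau carries on. My reckoning reads the stall as loss of second end groups, though an equilibrium fits these readings too. Dividing the two rates and integrating down to zero B gives Bc = (Ac − A) + x·ln(Ac/A), with Ac and Bc the charges and x = kd/k the crossing concentration, the A at which a second end group is as likely to decompose as to couple, a Km for the share. The readings at 8.00 h and 12.0 h average 44.5% first end groups, so these readings, with their scatter, put x at 0.550 M. The charge stands above that crossing and the plateau below it, so control changes hands during the run. I would commit to c near 55.5%. The forecast, made from the same runs, says dp 2.15 (1.8 to 2.4) and c 55% (50% to 61%), since “both predict the plateau persists”.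

The flask gives dp 2.12 and c 55.2%, inside those ranges.

    first end groups + second end groups ⇌ links + released group (K = 280, k = 0.409 M⁻¹ h⁻¹)
    second end groups → decomposed reagent (k = 0.213 h⁻¹)
    links → over-reaction product (k = 7.63 × 10⁻⁴ h⁻¹)

In the flask, forward coupling uses second end groups 1.9 times as fast as decomposition at the start and 1.4 times at 0.0439 d, and by 2.50 d first end groups stand at 0.448 M, which is 0.816 of the 0.550 M read from the winter run, with second end groups, the limiting reagent, at 0.108% of their charge. The neighbour charged with 0.40 M of first end groups starts below that read crossing, at 0.727 of it, and holds more decomposed reagent than the flask's 0.447 M at 2.50 d, namely 0.709 M.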